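**Plan**

- Retrosynthesis: the carbinol C–O bond and the ring D–CH2 bond are cut first, which leads back to a ring A vinyl group and a ring D bromide. The CH2–CH2 bridge between rings B and C is then cut (Wittig olefination, diimide reduction), followed by the two diaryl ether C–O bonds (SNAr).
- Forward: a ring A–O–ring B aldehyde (from methyl gallate and 4-fluorobenzaldehyde) and a ring C–O–ring D phosphonium salt (from 2-fluoro-3-hydroxybenzaldehyde and 3-bromophenol) are joined through the B–C bridge. The gallate ester is then converted into the vinyl group, and the 18-membered macrocycle, the only ring formed, is closed last.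
- Enabling feature: the CH(OH)–CH2 link between rings A and D is a latent vinyl group on ring A. Its terminal carbon is the one bonded to ring D and its internal, benzylic carbon is the one bearing oxygen, so a 1,2-diboration followed by coupling of the primary C–B bond with the ring D bromide closes the ring and leaves a benzylic C–B bond for oxidation.
- Stereochemistry: the single (S) centre comes from the enantioselective platinum-catalysed diboration (chiral TADDOL phosphonite) and is carried into the carbinol by C–B oxidation with retention.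
- Protection: a diphenylmethylene ketal on the ring A catechol and a benzyl ether on the ring C phenol, both removed by the final hydrogenolysis.

Key step: step 12

Assumption: the (S,S)-configured phosphonite is taken to deliver boron to the si face of the internal vinyl carbon of 16, which gives (S)-18; if a small-scale run shows the opposite sense, the (R,R)-ligand from the other tartrate is used and nothing else changes.

**Route**

Step 1
Reactants: 1 methyl gallate
Product: 2 methyl 7-hydroxy-2,2-diphenyl-1,3-benzodioxole-5-carboxylate
Conditions: Ph2CCl2, neat, 170–180 °C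
Reagents that add atoms: dichlorodiphenylmethane, ClC(Cl)(c1ccccc1)c1ccccc1
Why: Diphenylmethylene ketal formation can only bridge two adjacent hydroxyls, and since the 3,4- and 4,5-pairs of methyl gallate are equivalent a single ketal with one free phenol should result.

Step 2
Reactants: 2 methyl 7-hydroxy-2,2-diphenyl-1,3-benzodioxole-5-carboxylate; 3 4-fluorobenzaldehyde
Product: 4 methyl 7-(4-formylphenoxy)-2,2-diphenyl-1,3-benzodioxole-5-carboxylate
Conditions: K2CO3, DMF, 120 °C
Reagents that add atoms: none
Why: Nucleophilic aromatic substitution (SNAr) of the fluoride para to the formyl group by the phenoxide of 2 is the standard entry to bisbibenzyl diaryl ethers and leaves ester and ketal untouched.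

Step 3
Reactants: 5 2-fluoro-3-hydroxybenzaldehyde
Product: 6 3-(benzyloxy)-2-fluorobenzaldehyde
Conditions: BnBr, K2CO3, DMF, rt
Reagents that add atoms: benzyl bromide, BrCc1ccccc1
Why: Williamson etherification of the phenol, which installs a group on ring C that can be removed at the end under neutral conditions.

Step 4
Reactants: 6 3-(benzyloxy)-2-fluorobenzaldehyde; 7 3-bromophenol
Product: 8 3-(benzyloxy)-2-(3-bromophenoxy)benzaldehyde
Conditions: K2CO3, DMAc, 130 °C
Reagents that add atoms: none
Why: SNAr at the fluorine ortho to the formyl group, while the unactivated C–Br bond of ring D should not react under these conditions.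

Step 5
Reactants: 8 3-(benzyloxy)-2-(3-bromophenoxy)benzaldehyde
Product: 9 [3-(benzyloxy)-2-(3-bromophenoxy)phenyl]methanol
Conditions: NaBH4, THF/MeOH, 0 °C
Reagents that add atoms: none
Why: Hydride reduction of the aldehyde to the benzylic alcohol, with aryl bromide and ethers inert.

Step 6
Reactants: 9 [3-(benzyloxy)-2-(3-bromophenoxy)phenyl]methanol
Product: 10 {[3-(benzyloxy)-2-(3-bromophenoxy)phenyl]methyl}triphenylphosphonium bromide
Conditions: PPh3·HBr, MeCN, reflux
Reagents that add atoms: triphenylphosphine hydrobromide, [Br-].[PH+](c1ccccc1)(c1ccccc1)c1ccccc1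
Why: Acid-promoted substitution of the benzylic hydroxyl by triphenylphosphine gives the phosphonium salt in one operation, and the aryl benzyl ether tolerates this weak acid.

Step 7
Reactants: 4 methyl 7-(4-formylphenoxy)-2,2-diphenyl-1,3-benzodioxole-5-carboxylate; 10 {[3-(benzyloxy)-2-(3-bromophenoxy)phenyl]methyl}triphenylphosphonium bromide
Product: 12 methyl 7-(4-{2-[3-(benzyloxy)-2-(3-bromophenoxy)phenyl]ethenyl}phenoxy)-2,2-diphenyl-1,3-benzodioxole-5-carboxylate (E/Z mixture), via benzylic ylide 11 (not isolated)
Conditions: K2CO3, 18-crown-6 (cat.), CH2Cl2, reflux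
Reagents that add atoms: none
Why: Wittig olefination of the ring B aldehyde with the semi-stabilised benzylic ylide builds the two-carbon B–C bridge, and the alkene geometry is irrelevant because the double bond is reduced next.

Step 8
Reactants: 12 stilbene (E/Z mixture)
Product: 13 methyl 7-(4-{2-[3-(benzyloxy)-2-(3-bromophenoxy)phenyl]ethyl}phenoxy)-2,2-diphenyl-1,3-benzodioxole-5-carboxylate
Conditions: TsNHNH2 (excess, in portions), NaOAc, DME/H2O, reflux
Reagents that add atoms: none
Why: Diimide reduction transfers two hydrogens to the C=C bond in a concerted way and, unlike hydrogenation over palladium, should spare the aryl bromide, the benzyl ether and the diphenylmethylene ketal.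

Step 9
Reactants: 13 bibenzyl methyl ester
Product: 14 [7-(4-{2-[3-(benzyloxy)-2-(3-bromophenoxy)phenyl]ethyl}phenoxy)-2,2-diphenyl-1,3-benzodioxol-5-yl]methanol
Conditions: i-Bu2AlH, CH2Cl2, −78 → 0 °C; aq. potassium sodium tartrate
Reagents that add atoms: none
Why: Aluminium hydride reduction of the benzoate ester to the primary benzylic alcohol, at a temperature at which the C–Br bond is not reduced.

Step 10
Reactants: 14 ring A benzylic alcohol
Product: 15 7-(4-{2-[3-(benzyloxy)-2-(3-bromophenoxy)phenyl]ethyl}phenoxy)-2,2-diphenyl-1,3-benzodioxole-5-carbaldehyde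
Conditions: MnO2, CH2Cl2, rt
Reagents that add atoms: none
Why: MnO2 oxidises benzylic alcohols selectively to aldehydes without over-oxidation.

Step 11
Reactants: 15 ring A aldehyde
Product: 16 5-ethenyl-7-(4-{2-[3-(benzyloxy)-2-(3-bromophenoxy)phenyl]ethyl}phenoxy)-2,2-diphenyl-1,3-benzodioxole (seco styrene with ring D bromide)
Conditions: Ph3PCH3Br, KOtBu, THF, 0 °C → rt
Reagents that add atoms: methyltriphenylphosphonium bromide, [Br-].C[P+](c1ccccc1)(c1ccccc1)c1ccccc1
Why: Wittig methylenation of the aromatic aldehyde installs the vinyl group that carries both carbons of the future CH(OH)–CH2 link.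

Step 12
Reactants: 16 seco styrene with ring D bromide; 17 bis(pinacolato)diboron
Product: 19 macrocyclic (S)-benzylic pinacol boronate (18-membered ring closed at the ring D–CH2 bond), via (S)-1,2-bis(boronate) 18 (not isolated)
Conditions: Pt(dba)3 (3 mol%), (S,S)-TADDOL phenylphosphonite bearing 3,5-diisopropylphenyl groups (6 mol%), B2pin2 (1.05 equiv), THF, 60 °C; then syringe-pump addition to Pd(OAc)2 (10 mol%), RuPhos (12 mol%), KOH, THF/H2O, 70 °C, ca. 2 mM
Reagents that add atoms: bis(pinacolato)diboron 17, CC1(C)OB(OC1(C)C)B1OC(C)(C)C(C)(C)O1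
Why: The B–B bond adds oxidatively to zerovalent platinum, the ring A vinyl group inserts into a Pt–B bond and C–B reductive elimination gives bis(boronate) 18; after dilution the ring D C–Br bond adds to zerovalent palladium, the primary C–B bond transmetalates and C(sp3)–C(sp2) reductive elimination forms the ring D–CH2 bond. The closest known reaction type is the one-pot platinum-catalysed enantioselective diboration of terminal alkenes followed by Suzuki–Miyaura coupling of the primary boronate, run here intramolecularly in the manner of a macrocyclising B-alkyl Suzuki coupling. The 18-membered ring closes end-to-end by this C–C coupling between the CH2 terminus and the bromine-bearing carbon of ring D, under pseudo-high dilution, with the two diaryl ether hinges and the ortho and meta substitution of rings C and D folding the chain back on itself. The one stereocentre is set in the insertion step by the chiral phosphonite on platinum, which should deliver boron to the si face of the internal vinyl carbon, and it is not touched during the coupling. The step needs the primary boronate to couple rather than the secondary benzylic one and ring closure to outrun oligomerisation; the first should follow from the faster transmetalation of the unhindered primary C–B bond activated by the vicinal boron under RuPhos/KOH, the second from slow addition, while the near-stoichiometric amount of B2pin2 limits borylation of the aryl bromide.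

Step 13
Reactants: 19 macrocyclic (S)-benzylic pinacol boronate
Product: 20 macrocyclic (S)-carbinol with ring A diphenylmethylene ketal and ring C benzyl ether
Conditions: 30% H2O2, 3 M NaOH, THF, 0 °C → rt
Reagents that add atoms: hydrogen peroxide, OO
Why: Hydroperoxide adds to boron and the benzylic carbon migrates from boron to oxygen with retention (boronate oxidation), so the (S) configuration set in step 12 is transferred unchanged to the carbinol.

Step 14
Reactants: 20 protected macrocyclic (S)-carbinol
Product: 21 CNP0333307.1, the (S)-configured target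
Conditions: H2 (1 atm), 10% Pd on carbon, EtOAc/THF, rt
Reagents that add atoms: none
Why: Hydrogenolysis of the aryl benzyl ether and of the doubly benzylic ketal C–O bonds is expected to be much faster under neutral conditions than cleavage of the secondary benzylic C–OH bond, so all three phenols are freed while the carbinol and its configuration are kept.

**Compound list**

1 | methyl gallate | COC(=O)c1cc(O)c(O)c(O)c1 | starting material
2 | methyl 7-hydroxy-2,2-diphenyl-1,3-benzodioxole-5-carboxylate | COC(=O)c1cc(O)c2OC(c3ccccc3)(c3ccccc3)Oc2c1 | intermediate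
3 | 4-fluorobenzaldehyde | O=Cc1ccc(F)cc1 | starting material
4 | methyl 7-(4-formylphenoxy)-2,2-diphenyl-1,3-benzodioxole-5-carboxylate | COC(=O)c1cc(Oc2ccc(C=O)cc2)c2OC(c3ccccc3)(c3ccccc3)Oc2c1 | intermediate
5 | 2-fluoro-3-hydroxybenzaldehyde | O=Cc1cccc(O)c1F | starting material
6 | 3-(benzyloxy)-2-fluorobenzaldehyde | O=Cc1cccc(OCc2ccccc2)c1F | intermediate
7 | 3-bromophenol | Oc1cccc(Br)c1 | starting material
8 | 3-(benzyloxy)-2-(3-bromophenoxy)benzaldehyde | O=Cc1cccc(OCc2ccccc2)c1Oc1cccc(Br)c1 | intermediate
9 | [3-(benzyloxy)-2-(3-bromophenoxy)phenyl]methanol | OCc1cccc(OCc2ccccc2)c1Oc1cccc(Br)c1 | intermediate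
10 | {[3-(benzyloxy)-2-(3-bromophenoxy)phenyl]methyl}triphenylphosphonium bromide | [Br-].Brc1cccc(Oc2c(C[P+](c3ccccc3)(c3ccccc3)c3ccccc3)cccc2OCc2ccccc2)c1 | intermediate
11 | benzylic ylide, [3-(benzyloxy)-2-(3-bromophenoxy)benzylidene]triphenylphosphorane (not isolated) | Brc1cccc(Oc2c(C=P(c3ccccc3)(c3ccccc3)c3ccccc3)cccc2OCc2ccccc2)c1 | intermediate
12 | methyl 7-(4-{2-[3-(benzyloxy)-2-(3-bromophenoxy)phenyl]ethenyl}phenoxy)-2,2-diphenyl-1,3-benzodioxole-5-carboxylate, E/Z mixture | COC(=O)c1cc(Oc2ccc(C=Cc3cccc(OCc4ccccc4)c3Oc3cccc(Br)c3)cc2)c2OC(c3ccccc3)(c3ccccc3)Oc2c1 | intermediate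
13 | methyl 7-(4-{2-[3-(benzyloxy)-2-(3-bromophenoxy)phenyl]ethyl}phenoxy)-2,2-diphenyl-1,3-benzodioxole-5-carboxylate | COC(=O)c1cc(Oc2ccc(CCc3cccc(OCc4ccccc4)c3Oc3cccc(Br)c3)cc2)c2OC(c3ccccc3)(c3ccccc3)Oc2c1 | intermediate
14 | [7-(4-{2-[3-(benzyloxy)-2-(3-bromophenoxy)phenyl]ethyl}phenoxy)-2,2-diphenyl-1,3-benzodioxol-5-yl]methanol | OCc1cc(Oc2ccc(CCc3cccc(OCc4ccccc4)c3Oc3cccc(Br)c3)cc2)c2OC(c3ccccc3)(c3ccccc3)Oc2c1 | intermediate
15 | 7-(4-{2-[3-(benzyloxy)-2-(3-bromophenoxy)phenyl]ethyl}phenoxy)-2,2-diphenyl-1,3-benzodioxole-5-carbaldehyde | O=Cc1cc(Oc2ccc(CCc3cccc(OCc4ccccc4)c3Oc3cccc(Br)c3)cc2)c2OC(c3ccccc3)(c3ccccc3)Oc2c1 | intermediate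
16 | 5-ethenyl-7-(4-{2-[3-(benzyloxy)-2-(3-bromophenoxy)phenyl]ethyl}phenoxy)-2,2-diphenyl-1,3-benzodioxole (seco styrene with ring D bromide) | C=Cc1cc(Oc2ccc(CCc3cccc(OCc4ccccc4)c3Oc3cccc(Br)c3)cc2)c2OC(c3ccccc3)(c3ccccc3)Oc2c1 | intermediate
17 | bis(pinacolato)diboron | CC1(C)OB(OC1(C)C)B1OC(C)(C)C(C)(C)O1 | starting material
18 | (S)-1,2-bis(pinacolboryl)ethyl compound from 16, boron on both carbons of the former vinyl group (not isolated) | CC1(C)OB(OC1(C)C)C[C@@H](c1cc(Oc2ccc(CCc3cccc(OCc4ccccc4)c3Oc3cccc(Br)c3)cc2)c2OC(c3ccccc3)(c3ccccc3)Oc2c1)B1OC(C)(C)C(C)(C)O1 | intermediate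
19 | macrocyclic (S)-benzylic pinacol boronate: 18-membered ring, ring D–CH2–CH(Bpin)–ring A, ring A catechol as diphenylmethylene ketal, ring C phenol as benzyl ether | C1(c2ccccc2)(c2ccccc2)Oc2cc3cc(c2O1)Oc1ccc(cc1)CCc1cccc(OCc2ccccc2)c1Oc1cccc(c1)C[C@@H]3B1OC(C)(C)C(C)(C)O1 | intermediate
20 | macrocyclic (S)-carbinol, ring A catechol as diphenylmethylene ketal, ring C phenol as benzyl ether | C1(c2ccccc2)(c2ccccc2)Oc2cc3cc(c2O1)Oc1ccc(cc1)CCc1cccc(OCc2ccccc2)c1Oc1cccc(c1)C[C@@H]3O | intermediate
21 | CNP0333307.1, (S)-configured macrocyclic bisbibenzyl carbinol with free ring A catechol and ring C phenol | Oc1cc2cc(c1O)Oc1ccc(cc1)CCc1cccc(O)c1Oc1cccc(c1)C[C@@H]2O | target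

**Step count and risks**

Total step count: 14. Longest linear sequence: 12 steps (steps 3 to 14, from 2-fluoro-3-hydroxybenzaldehyde 5).

Step 12 (key step). What may go wrong: intermolecular coupling and oligomerisation overtaking closure of the 18-membered ring, incomplete enantioface selection on the electron-rich styrene, and protodeboronation or competing transmetalation of the benzylic C–B bond. Fallback: setting out from styrene 16, a Tsuji–Wacker oxidation (PdCl2, CuCl, O2, DMF/H2O, rt) should give the ring A methyl ketone F1. Intramolecular palladium-catalysed α-arylation of this ketone by the ring D bromide (Pd2(dba)3, Xantphos, NaOtBu, toluene, 80 °C, slow addition) would form the same CH2–ring D bond and give the macrocyclic aryl benzyl ketone F2. Noyori transfer hydrogenation with RuCl[(S,S)-TsDPEN](p-cymene) in HCO2H/Et3N should then set the (S) carbinol, and the route is rejoined at 20.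

Step 14. What may go wrong: hydrogenolytic loss of the benzylic hydroxyl group, which sits para to an oxygen on ring A and can also ionise towards a quinone methide once the phenols are free. Fallback: setting out from boronate 19, the hydrogenolysis (H2, 10% Pd on carbon, EtOAc) is run while the carbinol carbon still carries boron, which palladium does not cleave, and should give the triphenolic macrocyclic (S)-boronate F3. Oxidation of the C–B bond with H2O2 in pH 8 phosphate buffer/THF at 0 °C under argon then gives 21 directly.

Step 4. What may go wrong: slow displacement of a fluoride flanked by the formyl and benzyloxy groups, with base-induced degradation of the aldehyde (Cannizzaro or condensation pathways) at the temperature required. Fallback: setting out from aldehyde 6, treatment with I2 in aqueous NH3/THF converts the formyl group into the nitrile, giving 3-(benzyloxy)-2-fluorobenzonitrile F4, an activating group that tolerates forcing base. SNAr with 3-bromophenol 7 (K2CO3, DMSO, 120 °C) should give 3-(benzyloxy)-2-(3-bromophenoxy)benzonitrile F5. Partial reduction with i-Bu2AlH (toluene, −78 °C) and hydrolysis of the imine returns to the route at aldehyde 8.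

Further compounds
F1 | step 12 | 1-[7-(4-{2-[3-(benzyloxy)-2-(3-bromophenoxy)phenyl]ethyl}phenoxy)-2,2-diphenyl-1,3-benzodioxol-5-yl]ethanone (ring A methyl ketone) | CC(=O)c1cc(Oc2ccc(CCc3cccc(OCc4ccccc4)c3Oc3cccc(Br)c3)cc2)c2OC(c3ccccc3)(c3ccccc3)Oc2c1
F2 | step 12 | macrocyclic aryl benzyl ketone (ring A–C(=O)–CH2–ring D), ring A diphenylmethylene ketal, ring C benzyl ether | C1(c2ccccc2)(c2ccccc2)Oc2cc3cc(c2O1)Oc1ccc(cc1)CCc1cccc(OCc2ccccc2)c1Oc1cccc(c1)CC3=O
F3 | step 14 | triphenolic macrocyclic (S)-benzylic pinacol boronate | Oc1cc2cc(c1O)Oc1ccc(cc1)CCc1cccc(O)c1Oc1cccc(c1)C[C@@H]2B1OC(C)(C)C(C)(C)O1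
F4 | step 4 | 3-(benzyloxy)-2-fluorobenzonitrile | N#Cc1cccc(OCc2ccccc2)c1F
F5 | step 4 | 3-(benzyloxy)-2-(3-bromophenoxy)benzonitrile | N#Cc1cccc(OCc2ccccc2)c1Oc1cccc(Br)c1
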